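**Retrosynthetic overview**

- The target comes from a silyl-protected hydrindane aldehyde by desilylation and oxidation (secondary alcohol to ketone, aldehyde to acid).
- No ring exists until the last C–C bond-forming step. An intramolecular Diels–Alder reaction of a linear all-E tetraene enal then closes the cyclohexene and, through its tether, the cyclopentane in the same step, setting four stereocentres; the enal is installed by a Wittig reaction.
- The aldehyde for that Wittig reaction comes from anti-selective hydroboration of a 1,1-disubstituted alkene, which sets the ethyl-bearing centre next to the carbinol.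
- Key disconnection: the diene sigma bond (the future C6=C7 ring alkene) is made by a palladium/copper-catalysed syn hydro-dienylation of an internal alkyne with a dienyl iodide. The iodide is built from but-1-yne and phenylacetylene (iodochlorination, borylation, Negishi coupling, iododeboronation).
- The alkyne comes from syn propargylation of 2-ethylacrolein with a chiral allenylstannane made from hex-3-yn-2-one by asymmetric transfer hydrogenation.

Convention: locants for the bicyclic compounds are those of the systematic name of target 28 (C1 methyl-bearing, C2 oxygenated, C3 ethyl-bearing, C4 carboxyl-bearing, C5 styryl-bearing, C6=C7 alkene).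

**Route**

Step 1
Reactants: 1 but-1-yne
Product: 2 (E)-2-chloro-1-iodobut-1-ene
Conditions: ICl (1.05 equiv), CH2Cl2, −78 °C → 0 °C, dark
Reagents that add atoms: iodine monochloride, ClI
Why: Electrophilic iodochlorination of a terminal alkyne, in which chloride opens the iodonium ion at the substituted carbon from the opposite face (anti, Markovnikov), places I and Cl trans, and this relationship later becomes the trans arrangement of the styryl group and the diene carbon.

Step 2
Reactants: 2 (E)-2-chloro-1-iodobut-1-ene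
Product: 3 2-[(E)-2-chlorobut-1-en-1-yl]-4,4,5,5-tetramethyl-1,3,2-dioxaborolane
Conditions: B2pin2, PdCl2(PPh3)2 (3 mol %), PPh3 (6 mol %), KOPh, toluene, 50 °C
Reagents that add atoms: bis(pinacolato)diboron, CC1(C)OB(OC1(C)C)B1OC(C)(C)C(C)(C)O1
Why: In this Miyaura borylation zerovalent palladium inserts into C–I far faster than into C–Cl and the C–B bond forms with retention of alkene geometry.

Step 3
Reactants: 3 2-[(E)-2-chlorobut-1-en-1-yl]-4,4,5,5-tetramethyl-1,3,2-dioxaborolane; 4 ethynylbenzene (phenylacetylene)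
Product: 7 2-[(1E,3E)-2-ethyl-4-phenylbuta-1,3-dien-1-yl]-4,4,5,5-tetramethyl-1,3,2-dioxaborolane, via styrylzirconocene chloride 5 (not isolated), via styrylzinc chloride 6 (not isolated)
Conditions: 4, Cp2Zr(H)Cl, THF, rt; ZnCl2, 0 °C; then 3, Pd(P(t-Bu)3)2 (3 mol %), THF/NMP, 60 °C
Reagents that add atoms: none
Why: Syn hydrozirconation of the terminal alkyne gives the (E)-alkenyl metal, and transmetalation to zinc followed by Negishi coupling at the alkenyl chloride proceeds with retention at both partners while the pinacol boronate stays inert in the absence of base.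

Step 4
Reactants: 7 2-[(1E,3E)-2-ethyl-4-phenylbuta-1,3-dien-1-yl]-4,4,5,5-tetramethyl-1,3,2-dioxaborolane
Product: 8 [(1E,3E)-3-ethyl-4-iodobuta-1,3-dien-1-yl]benzene
Conditions: NaOH (aq), THF, 0 °C; then I2, 0 °C, dark
Reagents that add atoms: iodine, II
Why: Iododeboronation of the hydroxide-activated alkenylboronate replaces boron by iodine with retention of the alkene geometry.

Step 5
Reactants: 9 hex-3-yn-2-one
Product: 10 (2S)-hex-3-yn-2-ol
Conditions: Ru[(S,S)-TsDPEN](p-cymene) (0.5 mol %), i-PrOH, 28 °C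
Reagents that add atoms: none
Why: Noyori asymmetric transfer hydrogenation of the ynone, with the alkynyl group taking the place an aryl group occupies in the six-membered hydride/proton transfer, delivers hydride to one carbonyl face and sets the (S) carbinol.

Step 6
Reactants: 10 (2S)-hex-3-yn-2-ol
Product: 11 (2S)-hex-3-yn-2-yl methanesulfonate
Conditions: MsCl, Et3N, CH2Cl2, −78 °C → 0 °C
Reagents that add atoms: methanesulfonyl chloride, CS(=O)(=O)Cl
Why: Sulfonylation occurs at oxygen, so the stereocentre is untouched.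

Step 7
Reactants: 11 (2S)-hex-3-yn-2-yl methanesulfonate
Product: 12 (Ra)-tributyl(hexa-3,4-dien-3-yl)stannane
Conditions: Bu3SnH, LiN(i-Pr)2, THF, 0 °C; CuBr·SMe2, −78 °C; then 11, −78 °C
Reagents that add atoms: tributylstannane, CCCC[SnH](CCCC)CCCC
Why: Anti SN2' substitution of the propargylic mesylate by the stannylcopper reagent (Marshall allenylstannane synthesis) converts the (S) centre into the (Ra) allene axis.

Step 8
Reactants: 12 (Ra)-tributyl(hexa-3,4-dien-3-yl)stannane; 13 2-ethylacrolein (2-methylidenebutanal)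
Product: 14 (3R,4S)-2-ethyl-4-methyloct-1-en-5-yn-3-ol
Conditions: BF3·OEt2, CH2Cl2, −78 °C
Reagents that add atoms: none
Why: Marshall-type BF3-promoted allenylstannane addition (anti SE2' through an open antiperiplanar transition state) gives the syn homopropargylic alcohol, the allene axis fixing the methyl-bearing carbon as 4S and the syn preference of the α-substituted aldehyde fixing the carbinol as 3R.

Step 9
Reactants: 14 (3R,4S)-2-ethyl-4-methyloct-1-en-5-yn-3-ol
Product: 15 tert-butyl{[(3R,4S)-2-ethyl-4-methyloct-1-en-5-yn-3-yl]oxy}dimethylsilane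
Conditions: TBSOTf, 2,6-lutidine, CH2Cl2, −78 °C → 0 °C
Reagents that add atoms: tert-butyldimethylsilyl trifluoromethanesulfonate, CC(C)(C)[Si](C)(C)OS(=O)(=O)C(F)(F)F
Why: Silylation of the hindered secondary alcohol protects it from the hydride, base and oxidants of the following steps without touching a stereocentre.

Step 10
Reactants: 15 tert-butyl{[(3R,4S)-2-ethyl-4-methyloct-1-en-5-yn-3-yl]oxy}dimethylsilane; 8 [(1E,3E)-3-ethyl-4-iodobuta-1,3-dien-1-yl]benzene
Product: 16 tert-butyl{[(3R,4S,5E,7E,9E)-2,6,8-triethyl-4-methyl-10-phenyldeca-1,5,7,9-tetraen-3-yl]oxy}dimethylsilane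
Conditions: (IPr)CuCl (10 mol %; IPr = 1,3-bis(2,6-diisopropylphenyl)imidazol-2-ylidene), Pd(OAc)2 (5 mol %), XPhos (10 mol %), LiOt-Bu (1.5 equiv), (EtO)2MeSiH (2 equiv), toluene, 40 °C
Reagents that add atoms: none
Why: Proposed new method: (IPr)Cu–H, formed from (IPr)CuOt-Bu and the hydrosilane, should add syn across the alkyne with copper on the ethyl-bearing carbon (the bulky carbene ligand avoids the branched propargylic carbon, and the isolated 1,1-disubstituted alkene and the silyl ether are inert to it), the alkenylcopper then transmetalates to the dienylpalladium iodide formed by oxidative addition of 8 to zerovalent palladium, and reductive elimination forges the diene sigma bond (the future C6–C7 ring bond) with the 5E geometry fixed by the syn addition and the dienyl geometry retained; the closest known reaction type is the cooperative copper hydride/palladium hydroarylation of alkynes with aryl halides, which has not been shown for an unsymmetrical dialkyl alkyne with a dienyl iodide.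

Step 11
Reactants: 16 tert-butyl{[(3R,4S,5E,7E,9E)-2,6,8-triethyl-4-methyl-10-phenyldeca-1,5,7,9-tetraen-3-yl]oxy}dimethylsilane
Product: 18 (2S,3R,4S,5E,7E,9E)-3-[(tert-butyldimethylsilyl)oxy]-2,6,8-triethyl-4-methyl-10-phenyldeca-5,7,9-trien-1-ol, via alkyl-9-BBN adduct 17 (not isolated)
Conditions: 9-BBN (2 equiv), THF, 0 °C → rt; then NaOH (aq), H2O2, 0 °C
Reagents that add atoms: hydrogen peroxide, OO
Why: In this substrate-controlled hydroboration–oxidation (Still–Barrish type) 9-BBN reacts with the 1,1-disubstituted alkene much faster than with the conjugated di- and trisubstituted alkenes and adds to the face dictated by the neighbouring silyloxy-bearing carbon in the conformer of least allylic strain, giving the anti relationship and hence the (2S) ethyl-bearing centre.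

Step 12
Reactants: 18 (2S,3R,4S,5E,7E,9E)-3-[(tert-butyldimethylsilyl)oxy]-2,6,8-triethyl-4-methyl-10-phenyldeca-5,7,9-trien-1-ol
Product: 19 (2R,3R,4S,5E,7E,9E)-3-[(tert-butyldimethylsilyl)oxy]-2,6,8-triethyl-4-methyl-10-phenyldeca-5,7,9-trienal
Conditions: Dess–Martin periodinane, NaHCO3, CH2Cl2, 0 °C → rt
Reagents that add atoms: none
Why: Dess–Martin oxidation under buffered, non-basic conditions gives the α-branched aldehyde without epimerisation (the descriptor changes from 2S to 2R only through the priority change).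

Step 13
Reactants: 20 1-bromopropane
Product: 21 triphenyl(propyl)phosphonium bromide
Conditions: PPh3, toluene, 110 °C
Reagents that add atoms: triphenylphosphine, c1ccc(cc1)P(c1ccccc1)c1ccccc1
Why: SN2 alkylation of the phosphine by the primary bromide gives the phosphonium salt.

Step 14
Reactants: 21 triphenyl(propyl)phosphonium bromide; 22 ethyl formate
Product: 24 2-(triphenyl-λ5-phosphanylidene)butanal, via propylidenetriphenylphosphorane 23 (not isolated)
Conditions: KOt-Bu, THF, 0 °C; then HCO2Et, 0 °C → rt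
Reagents that add atoms: none
Why: Deprotonation gives the ylide, and its C-formylation by the formate ester (ylide acylation) followed by loss of the acidic α-proton gives the stabilised formyl ylide.

Step 15
Reactants: 19 (2R,3R,4S,5E,7E,9E)-3-[(tert-butyldimethylsilyl)oxy]-2,6,8-triethyl-4-methyl-10-phenyldeca-5,7,9-trienal; 24 2-(triphenyl-λ5-phosphanylidene)butanal
Product: 26 (1S,2R,3S,3aR,4R,5S,7aR)-2-[(tert-butyldimethylsilyl)oxy]-3,4,5,7-tetraethyl-1-methyl-5-[(E)-2-phenylethenyl]-2,3,3a,4,5,7a-hexahydro-1H-indene-4-carbaldehyde, via tetraene enal 25 (not isolated)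
Conditions: 24 (2.5 equiv), BHT (cat.), toluene, 90 °C, then 110 °C
Reagents that add atoms: none
Why: Wittig olefination with the stabilised ylide gives the (E)-2-ethyl enal, which then undergoes the intramolecular Diels–Alder reaction through the trans-fused transition state with the formyl group endo, the faces of diene and dienophile both being fixed in the same (matched) sense by allylic 1,3-strain at the two allylic stereocentres (each C–H eclipses the neighbouring ethyl-substituted alkene carbon), which sets C3a, C4, C5 and C7a.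

Step 16
Reactants: 26 (1S,2R,3S,3aR,4R,5S,7aR)-2-[(tert-butyldimethylsilyl)oxy]-3,4,5,7-tetraethyl-1-methyl-5-[(E)-2-phenylethenyl]-2,3,3a,4,5,7a-hexahydro-1H-indene-4-carbaldehyde
Product: 27 (1S,2R,3S,3aR,4R,5S,7aR)-3,4,5,7-tetraethyl-2-hydroxy-1-methyl-5-[(E)-2-phenylethenyl]-2,3,3a,4,5,7a-hexahydro-1H-indene-4-carbaldehyde
Conditions: HF·pyridine, pyridine, THF, 0 °C → rt
Reagents that add atoms: none
Why: Fluoride-mediated desilylation cleaves the hindered secondary silyl ether without touching the neopentyl aldehyde or the alkenes, and the rigid trans-fused skeleton keeps the hydroxyl and formyl groups too far apart for lactol formation.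

Step 17
Reactants: 27 (1S,2R,3S,3aR,4R,5S,7aR)-3,4,5,7-tetraethyl-2-hydroxy-1-methyl-5-[(E)-2-phenylethenyl]-2,3,3a,4,5,7a-hexahydro-1H-indene-4-carbaldehyde
Product: 28 (1S,3S,3aR,4R,5S,7aR)-3,4,5,7-tetraethyl-1-methyl-2-oxo-5-[(E)-2-phenylethenyl]-2,3,3a,4,5,7a-hexahydro-1H-indene-4-carboxylic acid
Conditions: CrO3, H2SO4, H2O, acetone, 0 °C (Jones oxidation)
Reagents that add atoms: water, O
Why: Jones oxidation converts the secondary alcohol into the ketone and the aldehyde (through its hydrate) into the acid in one operation, and the two stereocentres next to the new ketone already carry their substituents cis to the adjacent ring-fusion hydrogen, which is expected to be the more stable arrangement, so brief acid exposure should not scramble them.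

**Compound list**

1 | but-1-yne | CCC#C | starting material
2 | (E)-2-chloro-1-iodobut-1-ene | CC/C(Cl)=C\I | intermediate
3 | 2-[(E)-2-chlorobut-1-en-1-yl]-4,4,5,5-tetramethyl-1,3,2-dioxaborolane | CC/C(Cl)=C\B1OC(C)(C)C(C)(C)O1 | intermediate
4 | ethynylbenzene (phenylacetylene) | C#Cc1ccccc1 | starting material
5 | chlorobis(cyclopentadienyl)[(E)-2-phenylethenyl]zirconium | Cl[Zr](/C=C/c1ccccc1)(C1C=CC=C1)C1C=CC=C1 | intermediate (not isolated)
6 | chloro[(E)-2-phenylethenyl]zinc | Cl[Zn]/C=C/c1ccccc1 | intermediate (not isolated)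
7 | 2-[(1E,3E)-2-ethyl-4-phenylbuta-1,3-dien-1-yl]-4,4,5,5-tetramethyl-1,3,2-dioxaborolane | CC/C(/C=C/c1ccccc1)=C\B1OC(C)(C)C(C)(C)O1 | intermediate
8 | [(1E,3E)-3-ethyl-4-iodobuta-1,3-dien-1-yl]benzene | CC/C(/C=C/c1ccccc1)=C\I | intermediate
9 | hex-3-yn-2-one | CCC#CC(C)=O | starting material
10 | (2S)-hex-3-yn-2-ol | CCC#C[C@H](C)O | intermediate
11 | (2S)-hex-3-yn-2-yl methanesulfonate | CCC#C[C@H](C)OS(C)(=O)=O | intermediate
12 | (Ra)-tributyl(hexa-3,4-dien-3-yl)stannane | [H]C(C)=[C@@]=C(CC)[Sn](CCCC)(CCCC)CCCC | intermediate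
13 | 2-ethylacrolein (2-methylidenebutanal) | CCC(=C)C=O | starting material
14 | (3R,4S)-2-ethyl-4-methyloct-1-en-5-yn-3-ol | CCC#C[C@H](C)[C@@H](O)C(CC)=C | intermediate
15 | tert-butyl{[(3R,4S)-2-ethyl-4-methyloct-1-en-5-yn-3-yl]oxy}dimethylsilane | CCC#C[C@H](C)[C@@H](O[Si](C)(C)C(C)(C)C)C(CC)=C | intermediate
16 | tert-butyl{[(3R,4S,5E,7E,9E)-2,6,8-triethyl-4-methyl-10-phenyldeca-1,5,7,9-tetraen-3-yl]oxy}dimethylsilane | c1ccccc1/C=C/C(CC)=C/C(CC)=C/[C@H](C)[C@@H](O[Si](C)(C)C(C)(C)C)C(CC)=C | intermediate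
17 | alkyl-9-BBN adduct of 16 (9-borabicyclo[3.3.1]nonan-9-yl on C1; the three stereocentres arranged as in 18) | c1ccccc1/C=C/C(CC)=C/C(CC)=C/[C@H](C)[C@@H](O[Si](C)(C)C(C)(C)C)[C@@H](CC)CB1C2CCCC1CCC2 | intermediate (not isolated)
18 | (2S,3R,4S,5E,7E,9E)-3-[(tert-butyldimethylsilyl)oxy]-2,6,8-triethyl-4-methyl-10-phenyldeca-5,7,9-trien-1-ol | c1ccccc1/C=C/C(CC)=C/C(CC)=C/[C@H](C)[C@@H](O[Si](C)(C)C(C)(C)C)[C@@H](CC)CO | intermediate
19 | (2R,3R,4S,5E,7E,9E)-3-[(tert-butyldimethylsilyl)oxy]-2,6,8-triethyl-4-methyl-10-phenyldeca-5,7,9-trienal | c1ccccc1/C=C/C(CC)=C/C(CC)=C/[C@H](C)[C@@H](O[Si](C)(C)C(C)(C)C)[C@@H](CC)C=O | intermediate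
20 | 1-bromopropane | CCCBr | starting material
21 | triphenyl(propyl)phosphonium bromide | CCC[P+](c1ccccc1)(c1ccccc1)c1ccccc1.[Br-] | intermediate
22 | ethyl formate | CCOC=O | starting material
23 | propylidenetriphenylphosphorane | CCC=P(c1ccccc1)(c1ccccc1)c1ccccc1 | intermediate (not isolated)
24 | 2-(triphenyl-λ5-phosphanylidene)butanal | CCC(C=O)=P(c1ccccc1)(c1ccccc1)c1ccccc1 | intermediate
25 | (2E,4S,5R,6S,7E,9E,11E)-5-[(tert-butyldimethylsilyl)oxy]-2,4,8,10-tetraethyl-6-methyl-12-phenyldodeca-2,7,9,11-tetraenal | c1ccccc1/C=C/C(CC)=C/C(CC)=C/[C@H](C)[C@@H](O[Si](C)(C)C(C)(C)C)[C@@H](CC)/C=C(CC)/C=O | intermediate (not isolated)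
26 | (1S,2R,3S,3aR,4R,5S,7aR)-2-[(tert-butyldimethylsilyl)oxy]-3,4,5,7-tetraethyl-1-methyl-5-[(E)-2-phenylethenyl]-2,3,3a,4,5,7a-hexahydro-1H-indene-4-carbaldehyde | CCC1=C[C@@](/C=C/c2ccccc2)(CC)[C@](CC)(C=O)[C@@H]2[C@@H]1[C@H](C)[C@@H](O[Si](C)(C)C(C)(C)C)[C@H]2CC | intermediate
27 | (1S,2R,3S,3aR,4R,5S,7aR)-3,4,5,7-tetraethyl-2-hydroxy-1-methyl-5-[(E)-2-phenylethenyl]-2,3,3a,4,5,7a-hexahydro-1H-indene-4-carbaldehyde | CCC1=C[C@@](/C=C/c2ccccc2)(CC)[C@](CC)(C=O)[C@@H]2[C@@H]1[C@H](C)[C@@H](O)[C@H]2CC | intermediate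
28 | (1S,3S,3aR,4R,5S,7aR)-3,4,5,7-tetraethyl-1-methyl-2-oxo-5-[(E)-2-phenylethenyl]-2,3,3a,4,5,7a-hexahydro-1H-indene-4-carboxylic acid | CCC1=C[C@@](/C=C/c2ccccc2)(CC)[C@](CC)(C(=O)O)[C@@H]2[C@@H]1[C@H](C)C(=O)[C@H]2CC | target

**Step count**

Total step count: 17.
Longest linear sequence: 11 steps (steps 5, 6, 7, 8, 9, 10, 11, 12, 15, 16, 17, from hex-3-yn-2-one 9). The dienyl iodide branch (steps 1 to 4) and the ylide branch (steps 13 and 14) run in parallel.

**Steps most likely to fail, with fallbacks**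

Step 10 (the proposed copper hydride/palladium hydro-dienylation). The risks are wrong regiochemistry of hydrocupration, simple reduction of 8, and slow transmetalation of the hindered alkenylcopper. The fallback uses known chemistry, sets out from 15 and comes back at 18, so steps 10 and 11 are both bypassed. Enyne 15 is hydroborated first (9-BBN, then NaOH/H2O2; the internal alkyne is inert) to give the alkynol (2S,3R,4S)-3-[(tert-butyldimethylsilyl)oxy]-2-ethyl-4-methyloct-5-yn-1-ol F1. Hydrozirconation with excess Cp2Zr(H)Cl (THF, 50 °C, where zirconium settles on the ethyl-bearing alkyne carbon) and an I2 quench give the alkenyl iodide (2S,3R,4S,5E)-3-[(tert-butyldimethylsilyl)oxy]-2-ethyl-6-iodo-4-methyloct-5-en-1-ol F2. Suzuki coupling of F2 with dienylboronate 7 (Pd(dppf)Cl2, K3PO4, DMF/H2O, rt) then gives 18.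

Step 11 (hydroboration in the presence of the conjugated triene). The risks are competing attack on the triene and low anti selectivity. The fallback moves the hydroboration ahead of the coupling, sets out from 14 and comes back at 18. Free alcohol 14 is hydroborated with 9-BBN (3 equiv, then NaOH/H2O2) to give the diol (2S,3R,4S)-2-ethyl-4-methyloct-5-yne-1,3-diol F3. Double silylation (TBSOTf, 2,6-lutidine) gives (2S,3R,4S)-1,3-bis[(tert-butyldimethylsilyl)oxy]-2-ethyl-4-methyloct-5-yne F4. The step 10 coupling of F4 with 8 gives (2S,3R,4S,5E,7E,9E)-1,3-bis[(tert-butyldimethylsilyl)oxy]-2,6,8-triethyl-4-methyl-10-phenyldeca-5,7,9-triene F5. Selective cleavage of the primary silyl ether (HF·pyridine, pyridine, THF, 0 °C) gives 18.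

Step 15 (Wittig/Diels–Alder cascade). The risks are low reactivity of the formyl ylide toward the hindered aldehyde, epimerisation on prolonged heating, and modest endo or facial selectivity in the thermal cycloaddition. The fallback builds the dienophile at the ester oxidation level and runs the cycloaddition as a separate, Lewis-acid-promoted low-temperature step; it sets out from 19 and comes back at 26. Methyl 2-bromobutanoate and PPh3 give (1-methoxy-1-oxobutan-2-yl)triphenylphosphonium bromide F6, and aqueous NaOH gives the ylide methyl 2-(triphenyl-λ5-phosphanylidene)butanoate F7. The more nucleophilic F7 olefinates 19 at 60 °C to the tetraene ester methyl (2E,4S,5R,6S,7E,9E,11E)-5-[(tert-butyldimethylsilyl)oxy]-2,4,8,10-tetraethyl-6-methyl-12-phenyldodeca-2,7,9,11-tetraenoate F8, a poor dienophile that survives isolation. Reduction with i-Bu2AlH (CH2Cl2, −78 °C) gives the allylic alcohol (2E,4S,5R,6S,7E,9E,11E)-5-[(tert-butyldimethylsilyl)oxy]-2,4,8,10-tetraethyl-6-methyl-12-phenyldodeca-2,7,9,11-tetraen-1-ol F9. MnO2 (CH2Cl2, rt) gives enal 25, now handled as an isolated compound, and Me2AlCl (CH2Cl2, −78 °C → −20 °C) promotes the endo-selective cycloaddition to 26.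

**Further compounds**

F1 | step 10 | (2S,3R,4S)-3-[(tert-butyldimethylsilyl)oxy]-2-ethyl-4-methyloct-5-yn-1-ol | CCC#C[C@H](C)[C@@H](O[Si](C)(C)C(C)(C)C)[C@@H](CC)CO
F2 | step 10 | (2S,3R,4S,5E)-3-[(tert-butyldimethylsilyl)oxy]-2-ethyl-6-iodo-4-methyloct-5-en-1-ol | CC/C(I)=C\[C@H](C)[C@@H](O[Si](C)(C)C(C)(C)C)[C@@H](CC)CO
F3 | step 11 | (2S,3R,4S)-2-ethyl-4-methyloct-5-yne-1,3-diol | CCC#C[C@H](C)[C@@H](O)[C@@H](CC)CO
F4 | step 11 | (2S,3R,4S)-1,3-bis[(tert-butyldimethylsilyl)oxy]-2-ethyl-4-methyloct-5-yne | CCC#C[C@H](C)[C@@H](O[Si](C)(C)C(C)(C)C)[C@@H](CC)CO[Si](C)(C)C(C)(C)C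
F5 | step 11 | (2S,3R,4S,5E,7E,9E)-1,3-bis[(tert-butyldimethylsilyl)oxy]-2,6,8-triethyl-4-methyl-10-phenyldeca-5,7,9-triene | c1ccccc1/C=C/C(CC)=C/C(CC)=C/[C@H](C)[C@@H](O[Si](C)(C)C(C)(C)C)[C@@H](CC)CO[Si](C)(C)C(C)(C)C
F6 | step 15 | (1-methoxy-1-oxobutan-2-yl)triphenylphosphonium bromide | CCC(C(=O)OC)[P+](c1ccccc1)(c1ccccc1)c1ccccc1.[Br-]
F7 | step 15 | methyl 2-(triphenyl-λ5-phosphanylidene)butanoate | CCC(C(=O)OC)=P(c1ccccc1)(c1ccccc1)c1ccccc1
F8 | step 15 | methyl (2E,4S,5R,6S,7E,9E,11E)-5-[(tert-butyldimethylsilyl)oxy]-2,4,8,10-tetraethyl-6-methyl-12-phenyldodeca-2,7,9,11-tetraenoate | c1ccccc1/C=C/C(CC)=C/C(CC)=C/[C@H](C)[C@@H](O[Si](C)(C)C(C)(C)C)[C@@H](CC)/C=C(CC)/C(=O)OC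
F9 | step 15 | (2E,4S,5R,6S,7E,9E,11E)-5-[(tert-butyldimethylsilyl)oxy]-2,4,8,10-tetraethyl-6-methyl-12-phenyldodeca-2,7,9,11-tetraen-1-ol | c1ccccc1/C=C/C(CC)=C/C(CC)=C/[C@H](C)[C@@H](O[Si](C)(C)C(C)(C)C)[C@@H](CC)/C=C(CC)/CO
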